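**Plan**
- Retrosynthesis: the C7 ketone/C6 carbinol is traced back through a C6 ketone to a cis-6,7-diol, and the C6–C7 bond of ring B is cut (pinacol) to give a ring A dialdehyde. Further cuts are the C4 gem-dimethyl group (from a C4 ketone), C5–C6 and C10–CH3 (conjugate methylation/formaldehyde aldol), C9–C10 (alkenyllithium plus vinylogous ester), C8–CH3 (carbomagnesiation) and C11–C12 (dianion alkylation).
- Enabling feature: ring B carries oxygen on both C6 (carbinol) and C7 (ketone conjugated to C8=C9). At the aldehyde level both carbons are acceptors, so a one-electron reductive coupling joins them, and the Z C8=C9 bond holds the C7 formyl group beside C10/C5.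
- Forward order: side chain with the C13 carbinol and the lactone masked as a methyl lactol acetal; Z tetrasubstituted alkenyl iodide; ring A attached, methylated at C10 and hydroxymethylated at C5; C4 gem-dimethyl; unmasking to the lactone dialdehyde; ring B closed last; redox adjustment at C6/C7.
- Stereochemistry: C13 from Sharpless epoxidation; C10 from a chiral NHC–copper catalyst; C5 from aldol trapping anti to the alkenyl group; the C8=C9 geometry from anti-carbomagnesiation; C6/C7 cis from samarium chelation, C6 then inverted through its ketone by hydroxyl-directed hydride delivery.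

Key step: step 15

Remark: labdane numbering is used (C1–C10 decalin, C11/C12 chain, C13 carbinol, C14, C15 lactone carbonyl, C16 OCH2, C17 methyl on C8, C18/C19 on C4, C20 on C10). Compounds 7–24 are anomer mixtures at the acetal carbon C15, which ends as the lactone carbonyl. TBS = tert-butyldimethylsilyl, TES = triethylsilyl. "Z-arm" = (2Z)-1-(TBSO)-5-[(3S)-3-(TBSO)-5-methoxyoxolan-3-yl]-2-methylpent-2-en-3-yl.

Step 1
Reactants: 1 2-methylprop-2-en-1-ol; 2 3-bromo-1-(trimethylsilyl)prop-1-yne
Product: 4 2-methylidene-6-(trimethylsilyl)hex-5-yn-1-ol, via dilithio dianion 3 (not isolated)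
Conditions: n-BuLi (2.2 equiv), TMEDA, Et2O/hexane, 0 °C → rt; then 2, THF, −78 → 0 °C
Reagents that add atoms: none
Why: Alkylation of the methallyl alcohol O,C-dianion at its allylic carbon by SN2 displacement of the propargylic bromide (the silyl cap blocks acetylide formation and SN2' attack) forms C11–C12; no stereocentre is formed.

Step 2
Reactants: 4 2-methylidene-6-(trimethylsilyl)hex-5-yn-1-ol
Product: 5 {(2R)-2-[4-(trimethylsilyl)but-3-yn-1-yl]oxiran-2-yl}methanol
Conditions: Ti(OiPr)4 (10 mol %), D-(−)-diethyl tartrate (12 mol %), t-BuOOH, 4 Å MS, CH2Cl2, −20 °C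
Reagents that add atoms: tert-butyl hydroperoxide, CC(C)(C)OO
Why: Sharpless asymmetric epoxidation of a 2-substituted allylic alcohol; the D-(−)-tartrate catalyst delivers oxygen to the face that gives the (R)-epoxide, which fixes C13 (it becomes (S) once C16 outranks C14).

Step 3
Reactants: 5 {(2R)-2-[4-(trimethylsilyl)but-3-yn-1-yl]oxiran-2-yl}methanol
Product: 6 (2S)-2-(prop-2-en-1-yl)-6-(trimethylsilyl)hex-5-yne-1,2-diol
Conditions: CH2=CHMgBr (3 equiv), CuI (10 mol %), THF, −40 → 0 °C
Reagents that add atoms: vinylmagnesium bromide, C=C[Mg]Br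
Why: Copper-catalysed Grignard opening of the 2,2-disubstituted epoxide at its unhindered CH2 terminus (C14) leaves the C13–O bond and its configuration untouched.

Step 4
Reactants: 6 (2S)-2-(prop-2-en-1-yl)-6-(trimethylsilyl)hex-5-yne-1,2-diol
Product: 8 (3S)-5-methoxy-3-[4-(trimethylsilyl)but-3-yn-1-yl]oxolan-3-ol, via lactol 7 (not isolated)
Conditions: O3, CH2Cl2/MeOH, −78 °C; Me2S; then CSA (cat.), MeOH, rt
Reagents that add atoms: methanol, CO
Why: Ozonolysis of the terminal alkene (much faster than attack on the silylalkyne) gives an aldehyde that closes onto the primary hydroxyl as a five-membered lactol, and Fischer acetalisation stores the future lactone as a base-stable methyl acetal.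

Step 5
Reactants: 8 (3S)-5-methoxy-3-[4-(trimethylsilyl)but-3-yn-1-yl]oxolan-3-ol
Product: 10 (3S)-3-(5-hydroxypent-3-yn-1-yl)-5-methoxyoxolan-3-ol, via dilithium acetylide alkoxide 9 (not isolated)
Conditions: MeLi·LiBr (2.5 equiv), THF, 0 °C → rt; then (CH2O)n, −20 °C → rt
Reagents that add atoms: formaldehyde (from paraformaldehyde), C=O
Why: Methyllithium cleaves the alkynyl–silicon bond to the lithium acetylide, which adds to formaldehyde (acetylide hydroxymethylation) to install C7 as the propargylic alcohol.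

Step 6
Reactants: 10 (3S)-3-(5-hydroxypent-3-yn-1-yl)-5-methoxyoxolan-3-ol
Product: 12 (3S)-3-[(3Z)-5-hydroxy-3-iodo-4-methylpent-3-en-1-yl]-5-methoxyoxolan-3-ol, via oxamagnesacycle 11 (not isolated)
Conditions: MeMgBr (5 equiv), CuI (15 mol %), THF, rt; then I2, −78 → 0 °C
Reagents that add atoms: methylmagnesium bromide, C[Mg]Br; iodine, II
Why: Alkoxide-directed anti-carbomagnesiation of the propargylic alcohol (Duboudin–Jousseaume type) puts methyl on C8 and magnesium on C9 in a five-membered chelate, and iodinolysis with retention gives the tetrasubstituted alkenyl iodide with iodine cis to the CH2OH group.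

Step 7
Reactants: 12 (3S)-3-[(3Z)-5-hydroxy-3-iodo-4-methylpent-3-en-1-yl]-5-methoxyoxolan-3-ol
Product: 13 (3S)-3-(TBSO)-3-[(3Z)-5-(TBSO)-3-iodo-4-methylpent-3-en-1-yl]-5-methoxyoxolane
Conditions: TBSOTf (2.5 equiv), 2,6-lutidine, CH2Cl2, −78 → 0 °C
Reagents that add atoms: tert-butyldimethylsilyl trifluoromethanesulfonate, CC(C)(C)[Si](C)(C)OS(=O)(=O)C(F)(F)F
Why: Silyl triflate silylation protects the primary allylic and the tertiary hydroxyl in one operation; at low temperature the methyl acetal should not be activated.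

Step 8
Reactants: 13 (3S)-3-(TBSO)-3-[(3Z)-5-(TBSO)-3-iodo-4-methylpent-3-en-1-yl]-5-methoxyoxolane; 14 3-ethoxycyclohex-2-en-1-one
Product: 17 3-(Z-arm)cyclohex-2-en-1-one, via alkenyllithium 15 (not isolated), via lithium carbinolate 16 (not isolated)
Conditions: t-BuLi (2.1 equiv), Et2O, −78 °C; then 14, −78 → −20 °C; then 0.5 M aq. HCl, THF, 0 °C, brief
Reagents that add atoms: water, O
Why: Iodine–lithium exchange with retention of alkene geometry, 1,2-addition to the vinylogous ester and acid-induced hydrolysis/transposition (Stork–Danheiser sequence) form C9–C10 at a carbonyl carbon; ether at −78 °C suppresses 1,4-silyl migration and the brief cold acid spares the acetal.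

Step 9
Reactants: 17 3-(Z-arm)cyclohex-2-en-1-one
Product: 19 (2R,3R)-2-(hydroxymethyl)-3-methyl-3-(Z-arm)cyclohexan-1-one, via magnesium enolate 18 (not isolated)
Conditions: Cu(OTf)2 (5 mol %), leucinol-derived N-mesityl hydroxyalkyl imidazolinium PF6 salt (7 mol %, antipode giving Si-face attack), MeMgBr (1.5 equiv), Et2O, −30 °C; then CH2O (gas), −78 °C
Reagents that add atoms: methylmagnesium bromide, C[Mg]Br; formaldehyde, C=O
Why: Copper/NHC-catalysed asymmetric conjugate addition of a Grignard reagent to a 3-alkenylcyclohexenone (1,4-selective; the 1,6-terminus C8 is fully substituted) sets C10 by catalyst control (methyl to the Si face), and the regiodefined magnesium enolate is trapped by aldol addition to formaldehyde anti to the bulky alkenyl group, setting C5 with C6 trans to C9; a minor C5 epimer would be removed at this stage.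

Step 10
Reactants: 19 (2R,3R)-2-(hydroxymethyl)-3-methyl-3-(Z-arm)cyclohexan-1-one
Product: 20 (2R,3R)-2-[(TBSO)methyl]-3-methyl-3-(Z-arm)cyclohexan-1-one
Conditions: TBSCl, imidazole, DMF, 0 °C → rt
Reagents that add atoms: tert-butyldimethylsilyl chloride, CC(C)(C)[Si](C)(C)Cl
Why: Standard silylation of the primary aldol hydroxyl blocks retro-aldol and dehydration in the steps that follow.

Step 11
Reactants: 20 (2R,3R)-2-[(TBSO)methyl]-3-methyl-3-(Z-arm)cyclohexan-1-one
Product: 21 tert-butyl({(1R,2R)-2-methyl-6-methylidene-2-(Z-arm)cyclohexyl}methoxy)dimethylsilane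
Conditions: Zn, CH2Br2, TiCl4, THF; then 20, CH2Cl2, 0 °C → rt
Reagents that add atoms: dibromomethane, BrCBr
Why: Lombardo–Takai methylenation converts the hindered, enolisable C4 ketone into the exocyclic alkene under non-basic conditions, so the epimerisable C5 centre and the β-silyloxy group are preserved.

Step 12
Reactants: 21 tert-butyl({(1R,2R)-2-methyl-6-methylidene-2-(Z-arm)cyclohexyl}methoxy)dimethylsilane
Product: 23 tert-butyl({(1R,6R)-2,2,6-trimethyl-6-(Z-arm)cyclohexyl}methoxy)dimethylsilane, via sulfonylhydrazide 22 (not isolated)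
Conditions: Fe(acac)3 (0.5 equiv), PhSiH3, H2C=N–NHSO2(n-C8H17), THF/MeOH, rt; then MeOH, 60 °C
Reagents that add atoms: formaldehyde octylsulfonylhydrazone, C=NNS(=O)(=O)CCCCCCCC
Why: Iron-hydride hydrogen-atom-transfer hydromethylation: Markovnikov H-atom transfer to the 1,1-disubstituted alkene gives the tertiary C4 radical, which adds to the formaldehyde hydrazone, and thermal loss of sulfinate and N2 leaves the second C4 methyl; the tetrasubstituted C8=C9 alkene is too hindered to compete.

Step 13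
Reactants: 23 tert-butyl({(1R,6R)-2,2,6-trimethyl-6-(Z-arm)cyclohexyl}methoxy)dimethylsilane
Product: 24 (2Z)-5-[(3S)-3,5-dihydroxyoxolan-3-yl]-3-[(1R,2R)-2-(hydroxymethyl)-1,3,3-trimethylcyclohexyl]-2-methylpent-2-en-1-ol
Conditions: 48% aq. HF, MeCN, 0 °C → rt
Reagents that add atoms: water, O
Why: Aqueous HF removes the three silyl ethers (fluoride-assisted Si–O cleavage) and hydrolyses the methyl acetal to the lactol in one acidic operation mild enough not to ionise the allylic alcohol.

Step 14
Reactants: 24 (2Z)-5-[(3S)-3,5-dihydroxyoxolan-3-yl]-3-[(1R,2R)-2-(hydroxymethyl)-1,3,3-trimethylcyclohexyl]-2-methylpent-2-en-1-ol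
Product: 25 (2Z)-3-[(1R,2R)-2-formyl-1,3,3-trimethylcyclohexyl]-5-[(3S)-3-hydroxy-5-oxooxolan-3-yl]-2-methylpent-2-enal
Conditions: Dess–Martin periodinane (5 equiv), NaHCO3, CH2Cl2, 0 °C → rt
Reagents that add atoms: none
Why: Dess–Martin oxidation takes the lactol to the γ-lactone and both primary alcohols to aldehydes under buffered, non-epimerising conditions (fast oxidation of both primary alcohols should outrun seven-membered lactol formation), while the tertiary C13 alcohol is inert.

Step 15
Reactants: 25 (2Z)-3-[(1R,2R)-2-formyl-1,3,3-trimethylcyclohexyl]-5-[(3S)-3-hydroxy-5-oxooxolan-3-yl]-2-methylpent-2-enal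
Product: 26 (5R,6S,7R,10R,13S)-6,7,13-trihydroxylabd-8-en-15,16-olide
Conditions: SmI2 (3 equiv), THF (0.005 M), −78 → 0 °C; aq. NH4Cl
Reagents that add atoms: none
Why: SmI2 (divalent samarium) transfers one electron to a formyl group, most readily the conjugated C7 one, and the samarium ketyl adds through its carbonyl carbon to the C6 aldehyde; a second electron transfer gives the trivalent samarium 6,7-diolate, which is protonated on work-up. The closest known reaction type is the SmI2-mediated intramolecular pinacol coupling of 1,6-dialdehydes to cis-cyclohexane-1,2-diols. Ring B closes by 6-exo-trig addition to the C6 carbonyl; the Z C8=C9 bond holds C7 beside C10, and attack of the allylic ketyl through C9 would only give a four-membered ring. The cis relation of the C6 and C7 oxygens follows from both being bound to one samarium in the cyclic transition state, and the face is set by the ring A stereocentres C5 and C10: the C6 oxygen takes the equatorial position, away from the axial methyls on C4 and C10. The step needs ring closure to outrun simple carbonyl reduction and intermolecular dimerisation, which high dilution, low temperature and the absence of an added proton donor should secure, while the lactone and tertiary alcohol are inert to SmI2 in THF.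

Step 16
Reactants: 26 (5R,6S,7R,10R,13S)-6,7,13-trihydroxylabd-8-en-15,16-olide
Product: 27 (5R,6S,7R,10R,13S)-6,13-dihydroxy-7-[(triethylsilyl)oxy]labd-8-en-15,16-olide
Conditions: TESCl (1.1 equiv), imidazole, CH2Cl2, −40 → −20 °C
Reagents that add atoms: triethylsilyl chloride, CC[Si](CC)(CC)Cl
Why: Regioselective silylation: the pseudoaxial allylic C7 hydroxyl lies on the open face, whereas the equatorial C6 hydroxyl is buttressed by the equatorial C4 methyl and the tertiary C13 hydroxyl does not react with a silyl chloride.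

Step 17
Reactants: 27 (5R,6S,7R,10R,13S)-6,13-dihydroxy-7-[(triethylsilyl)oxy]labd-8-en-15,16-olide
Product: 28 (5R,7R,10R,13S)-13-hydroxy-6-oxo-7-[(triethylsilyl)oxy]labd-8-en-15,16-olide
Conditions: Dess–Martin periodinane, NaHCO3, CH2Cl2, rt
Reagents that add atoms: none
Why: Dess–Martin oxidation of the only free secondary alcohol erases the wrongly configured C6 carbinol under neutral conditions that leave C5 and C7 intact.

Step 18
Reactants: 28 (5R,7R,10R,13S)-13-hydroxy-6-oxo-7-[(triethylsilyl)oxy]labd-8-en-15,16-olide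
Product: 29 (5R,7R,10R,13S)-7,13-dihydroxy-6-oxolabd-8-en-15,16-olide
Conditions: HF·pyridine, THF/pyridine, 0 °C
Reagents that add atoms: none
Why: Buffered fluoride desilylation frees the C7 hydroxyl without the acid or base that would isomerise the α-ketol.

Step 19
Reactants: 29 (5R,7R,10R,13S)-7,13-dihydroxy-6-oxolabd-8-en-15,16-olide
Product: 30 (5R,6R,7R,10R,13S)-6,7,13-trihydroxylabd-8-en-15,16-olide
Conditions: Me4NBH(OAc)3, MeCN/AcOH, −30 °C
Reagents that add atoms: none
Why: Hydroxyl-directed triacetoxyborohydride reduction (Evans–Saksena type): the boron bound to the pseudoaxial C7 oxygen delivers hydride to C6 on that same face, which is also the face not blocked by the axial C4 and C10 methyls, giving the axial (6R) carbinol of the trans-diol.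

Step 20
Reactants: 30 (5R,6R,7R,10R,13S)-6,7,13-trihydroxylabd-8-en-15,16-olide
Product: 31 (5R,6R,10R,13S)-6,13-dihydroxy-7-oxolabd-8-en-15,16-olide (target)
Conditions: MnO2, CH2Cl2, rt
Reagents that add atoms: none
Why: MnO2 oxidises only the allylic C7 alcohol to the enone; the trans-diaxial diol cannot form the cyclic ester needed for glycol cleavage, and the C6 and C13 alcohols are not allylic.

**Compound list**
1 | 2-methylprop-2-en-1-ol | CC(=C)CO | starting material
2 | 3-bromo-1-(trimethylsilyl)prop-1-yne | C[Si](C)(C)C#CCBr | starting material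
3 | dilithio O,C-dianion of 1 | [Li]CC(=C)CO[Li] | intermediate (not isolated)
4 | 2-methylidene-6-(trimethylsilyl)hex-5-yn-1-ol | C[Si](C)(C)C#CCCC(=C)CO | intermediate
5 | {(2R)-2-[4-(trimethylsilyl)but-3-yn-1-yl]oxiran-2-yl}methanol | C[Si](C)(C)C#CCC[C@@]1(CO)CO1 | intermediate
6 | (2S)-2-(prop-2-en-1-yl)-6-(trimethylsilyl)hex-5-yne-1,2-diol | C[Si](C)(C)C#CCC[C@@](O)(CO)CC=C | intermediate
7 | (4S)-4-[4-(trimethylsilyl)but-3-yn-1-yl]oxolane-2,4-diol (lactol, both anomers) | C[Si](C)(C)C#CCC[C@@]1(O)COC(O)C1 | intermediate (not isolated)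
8 | (3S)-5-methoxy-3-[4-(trimethylsilyl)but-3-yn-1-yl]oxolan-3-ol (both anomers) | C[Si](C)(C)C#CCC[C@@]1(O)COC(OC)C1 | intermediate
9 | dilithium acetylide alkoxide of (3S)-3-(but-3-yn-1-yl)-5-methoxyoxolan-3-ol | [Li]C#CCC[C@@]1(O[Li])COC(OC)C1 | intermediate (not isolated)
10 | (3S)-3-(5-hydroxypent-3-yn-1-yl)-5-methoxyoxolan-3-ol | OCC#CCC[C@@]1(O)COC(OC)C1 | intermediate
11 | cyclic alkenylmagnesium alkoxide (2,5-dihydro-1,2-oxamagnesole) from anti addition of MeMgBr to 10, tertiary oxygen as OMgBr | CC1=C(CC[C@@]2(O[Mg]Br)COC(OC)C2)[Mg]OC1 | intermediate (not isolated)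
12 | (3S)-3-[(3Z)-5-hydroxy-3-iodo-4-methylpent-3-en-1-yl]-5-methoxyoxolan-3-ol | OC/C(C)=C(/CC[C@@]1(O)COC(OC)C1)I | intermediate
13 | (3S)-3-(TBSO)-3-[(3Z)-5-(TBSO)-3-iodo-4-methylpent-3-en-1-yl]-5-methoxyoxolane | CC(C)(C)[Si](C)(C)OC/C(C)=C(/CC[C@@]1(O[Si](C)(C)C(C)(C)C)COC(OC)C1)I | intermediate
14 | 3-ethoxycyclohex-2-en-1-one | CCOC1=CC(=O)CCC1 | starting material
15 | alkenyllithium from 13 (lithium in place of iodine, geometry retained) | CC(C)(C)[Si](C)(C)OC/C(C)=C(/CC[C@@]1(O[Si](C)(C)C(C)(C)C)COC(OC)C1)[Li] | intermediate (not isolated)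
16 | lithium 3-ethoxy-1-(Z-arm)cyclohex-2-en-1-olate | CC(C)(C)[Si](C)(C)OC/C(C)=C(/CC[C@@]1(O[Si](C)(C)C(C)(C)C)COC(OC)C1)C2(O[Li])C=C(OCC)CCC2 | intermediate (not isolated)
17 | 3-(Z-arm)cyclohex-2-en-1-one | CC(C)(C)[Si](C)(C)OC/C(C)=C(/CC[C@@]1(O[Si](C)(C)C(C)(C)C)COC(OC)C1)C2=CC(=O)CCC2 | intermediate
18 | bromomagnesium enolate of (3R)-3-methyl-3-(Z-arm)cyclohexanone | CC(C)(C)[Si](C)(C)OC/C(C)=C(/CC[C@@]1(O[Si](C)(C)C(C)(C)C)COC(OC)C1)[C@]2(C)CCCC(O[Mg]Br)=C2 | intermediate (not isolated)
19 | (2R,3R)-2-(hydroxymethyl)-3-methyl-3-(Z-arm)cyclohexan-1-one | CC(C)(C)[Si](C)(C)OC/C(C)=C(/CC[C@@]1(O[Si](C)(C)C(C)(C)C)COC(OC)C1)[C@]2(C)CCCC(=O)[C@H]2CO | intermediate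
20 | (2R,3R)-2-[(TBSO)methyl]-3-methyl-3-(Z-arm)cyclohexan-1-one | CC(C)(C)[Si](C)(C)OC/C(C)=C(/CC[C@@]1(O[Si](C)(C)C(C)(C)C)COC(OC)C1)[C@]2(C)CCCC(=O)[C@H]2CO[Si](C)(C)C(C)(C)C | intermediate
21 | tert-butyl({(1R,2R)-2-methyl-6-methylidene-2-(Z-arm)cyclohexyl}methoxy)dimethylsilane | CC(C)(C)[Si](C)(C)OC/C(C)=C(/CC[C@@]1(O[Si](C)(C)C(C)(C)C)COC(OC)C1)[C@]2(C)CCCC(=C)[C@H]2CO[Si](C)(C)C(C)(C)C | intermediate
22 | N'-alkyl octane-1-sulfonohydrazide (C4 bearing CH3 and CH2NHNHSO2C8H17) | CC(C)(C)[Si](C)(C)OC/C(C)=C(/CC[C@@]1(O[Si](C)(C)C(C)(C)C)COC(OC)C1)[C@]2(C)CCCC(C)(CNNS(=O)(=O)CCCCCCCC)[C@H]2CO[Si](C)(C)C(C)(C)C | intermediate (not isolated)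
23 | tert-butyl({(1R,6R)-2,2,6-trimethyl-6-(Z-arm)cyclohexyl}methoxy)dimethylsilane | CC(C)(C)[Si](C)(C)OC/C(C)=C(/CC[C@@]1(O[Si](C)(C)C(C)(C)C)COC(OC)C1)[C@]2(C)CCCC(C)(C)[C@H]2CO[Si](C)(C)C(C)(C)C | intermediate
24 | (2Z)-5-[(3S)-3,5-dihydroxyoxolan-3-yl]-3-[(1R,2R)-2-(hydroxymethyl)-1,3,3-trimethylcyclohexyl]-2-methylpent-2-en-1-ol | OC/C(C)=C(/CC[C@@]1(O)COC(O)C1)[C@]2(C)CCCC(C)(C)[C@H]2CO | intermediate
25 | (2Z)-3-[(1R,2R)-2-formyl-1,3,3-trimethylcyclohexyl]-5-[(3S)-3-hydroxy-5-oxooxolan-3-yl]-2-methylpent-2-enal (key-step precursor) | O=C/C(C)=C(/CC[C@@]1(O)COC(=O)C1)[C@]2(C)CCCC(C)(C)[C@H]2C=O | intermediate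
26 | (5R,6S,7R,10R,13S)-6,7,13-trihydroxylabd-8-en-15,16-olide (cis-6,7-diol, key-step product) | CC1=C(CC[C@@]2(O)COC(=O)C2)[C@]2(C)CCCC(C)(C)[C@H]2[C@H](O)[C@@H]1O | intermediate
27 | (5R,6S,7R,10R,13S)-6,13-dihydroxy-7-[(triethylsilyl)oxy]labd-8-en-15,16-olide | CC1=C(CC[C@@]2(O)COC(=O)C2)[C@]2(C)CCCC(C)(C)[C@H]2[C@H](O)[C@@H]1O[Si](CC)(CC)CC | intermediate
28 | (5R,7R,10R,13S)-13-hydroxy-6-oxo-7-[(triethylsilyl)oxy]labd-8-en-15,16-olide | CC1=C(CC[C@@]2(O)COC(=O)C2)[C@]2(C)CCCC(C)(C)[C@H]2C(=O)[C@@H]1O[Si](CC)(CC)CC | intermediate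
29 | (5R,7R,10R,13S)-7,13-dihydroxy-6-oxolabd-8-en-15,16-olide | CC1=C(CC[C@@]2(O)COC(=O)C2)[C@]2(C)CCCC(C)(C)[C@H]2C(=O)[C@@H]1O | intermediate
30 | (5R,6R,7R,10R,13S)-6,7,13-trihydroxylabd-8-en-15,16-olide (trans-6,7-diol) | CC1=C(CC[C@@]2(O)COC(=O)C2)[C@]2(C)CCCC(C)(C)[C@H]2[C@@H](O)[C@@H]1O | intermediate
31 | (5R,6R,10R,13S)-6,13-dihydroxy-7-oxolabd-8-en-15,16-olide, CNP0324736.4 | CC1=C(CC[C@@]2(O)COC(=O)C2)[C@]2(C)CCCC(C)(C)[C@H]2[C@@H](O)C1=O | target

Total step count: 20. Longest linear sequence: 20 steps (1 → 31).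

**Steps most likely to fail**

Step 9. Methyl transfer to the β-carbon of 17 may be slow because of the flanking tetrasubstituted alkene, so that 1,2-addition competes, enantioface discrimination is weak, or the aldol trapping is not cleanly anti to the alkenyl group. The fallback reverses the roles and forms C9–C10 in the conjugate addition. It sets out from 13: iodine–lithium exchange (t-BuLi, Et2O, −78 °C) to 15 and transmetalation with Me2AlCl would give the alkenyl(dimethyl)alane F1. Its copper-catalysed asymmetric conjugate addition (copper thiophene-2-carboxylate, Cu(O2CC4H3S), with a chiral phosphinamine ligand, Et2O, −30 °C) to 3-methylcyclohex-2-en-1-one (CC1=CC(=O)CCC1) would give the dimethylaluminium enolate F2. Trapping F2 with gaseous formaldehyde returns to the route at 19.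

Step 15. Simple reduction of the formyl groups, intermolecular coupling or Z/E drift of the enal may outpace ring closure. The fallback keeps the C6–C7 ring B closure but forms the bond by metathesis. It sets out from 25: double methylenation (Ph3P=CH2, THF, −78 → 0 °C, aldehydes reacting faster than the lactone) would give the triene F3. Ring-closing metathesis with second-generation Grubbs catalyst (CH2Cl2, 40 °C) would close ring B as the labda-6,8-diene F4 with loss of ethene. Dihydroxylation (OsO4 cat., NMO, acetone/H2O) should take place at the disubstituted C6=C7 bond on the face away from the axial C4 and C10 methyls and so return to the route at 26.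

Step 16. Discrimination between the two secondary hydroxyls may be poor, with silylation at C6 or at both. The fallback sets out from 26 and uses the stereoelectronic rule for orthoester opening instead of steric selection. Trimethyl orthoacetate with PPTS would give the 6,7-cyclic orthoacetate F5, and mild aqueous acetic acid should open it to the axial C7 acetate F6 with the C6 hydroxyl free. Dess–Martin oxidation would give the 6-oxo 7-acetate F7, and NaBH4 (MeOH, −20 °C), approaching away from the axial methyls, the axial 6-hydroxy 7-acetate F8. Methanolysis (K2CO3, MeOH, 0 °C, then mild acid to re-close any opened lactone) returns to the route at 30.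

Further compounds
F1 | step 9 | alkenyl(dimethyl)alane from 13 (AlMe2 in place of iodine) | CC(C)(C)[Si](C)(C)OC/C(C)=C(/CC[C@@]1(O[Si](C)(C)C(C)(C)C)COC(OC)C1)[Al](C)C
F2 | step 9 | dimethylaluminium enolate of (3R)-3-methyl-3-(Z-arm)cyclohexanone | CC(C)(C)[Si](C)(C)OC/C(C)=C(/CC[C@@]1(O[Si](C)(C)C(C)(C)C)COC(OC)C1)[C@]2(C)CCCC(O[Al](C)C)=C2
F3 | step 15 | triene from double methylenation of 25 (C6 and C7 as vinyl groups) | C=C/C(C)=C(/CC[C@@]1(O)COC(=O)C1)[C@]2(C)CCCC(C)(C)[C@H]2C=C
F4 | step 15 | (5R,10R,13S)-13-hydroxylabda-6,8-dien-15,16-olide | CC1=C(CC[C@@]2(O)COC(=O)C2)[C@]2(C)CCCC(C)(C)[C@H]2C=C1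
F5 | step 16 | 6,7-O-(1-methoxyethylidene) cyclic orthoacetate of 26 | CC1=C(CC[C@@]2(O)COC(=O)C2)[C@]2(C)CCCC(C)(C)[C@H]2[C@@H]3OC(C)(OC)O[C@H]13
F6 | step 16 | (5R,6S,7R,10R,13S)-7-acetoxy-6,13-dihydroxylabd-8-en-15,16-olide | CC1=C(CC[C@@]2(O)COC(=O)C2)[C@]2(C)CCCC(C)(C)[C@H]2[C@H](O)[C@@H]1OC(C)=O
F7 | step 16 | (5R,7R,10R,13S)-7-acetoxy-13-hydroxy-6-oxolabd-8-en-15,16-olide | CC1=C(CC[C@@]2(O)COC(=O)C2)[C@]2(C)CCCC(C)(C)[C@H]2C(=O)[C@@H]1OC(C)=O
F8 | step 16 | (5R,6R,7R,10R,13S)-7-acetoxy-6,13-dihydroxylabd-8-en-15,16-olide | CC1=C(CC[C@@]2(O)COC(=O)C2)[C@]2(C)CCCC(C)(C)[C@H]2[C@@H](O)[C@@H]1OC(C)=O
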